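**Plan**

- Retrosynthesis: the acetate, the 8(17)-ene and the C5/C9 hydrogens lead back to a 5,8-dien-7-one. Its C1–C10 bond (ring A) is cut to a phenol carrying a 3-bromopropyl arm on C4. The arene is then cut at C9–C11 (Negishi), at C4–CH3 and C4–C5 (titanium methylation, aryl Grignard addition) and at C7–O.
- Forward: ring B is bought as the benzene ring of 2-bromo-m-xylene (C5–C10 with the C17 and C20 methyls). The C5 arm, the C9 side chain and the C7 oxygen are added in that order, ring A closes by dearomatisation, and ring B is then reduced and oxidised to the target pattern.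
- Enabling feature: in ring B the C7 oxygen stands para to C10, which carries the C20 methyl. Ring B (C5–C10) is therefore a masked 4-methylphenol whose para carbon can be alkylated by C1 without re-aromatising.
- Stereochemistry: C13 comes from methyl hydrogen (R)-3-methylglutarate, and C10 from a chiral ammonium–phenoxide ion pair in the ring-A closure. C5 and C9 come from two lithium–ammonia reductions that protonate anti to the C20 methyl, and C7 from α-face epoxidation of the 7-ene followed by epoxide-to-allylic-alcohol isomerisation.
- Labdane numbering (C1–C20) is used for the skeleton throughout.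

Key step: step 10

Remark: the sense of facial induction by the cinchona-derived ion pair cannot be predicted with certainty and is to be established on the first run.

**Route**

Step 1
Reactants: 1 methyl hydrogen (R)-3-methylglutarate
Product: 2 methyl (R)-5-hydroxy-3-methylpentanoate
Conditions: BH3·SMe2, THF, 0 °C to rt; MeOH quench
Reagents that add atoms: none
Why: Chemoselective borane reduction takes the free carboxylic acid much faster than the methyl ester, so only the acid terminus becomes CH2OH and the untouched C3 stereocentre is carried over; the hydroxy ester should be used at once to avoid lactonisation.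

Step 2
Reactants: 2 methyl (R)-5-hydroxy-3-methylpentanoate
Product: 3 methyl (S)-5-iodo-3-methylpentanoate
Conditions: I2, PPh3, imidazole, CH2Cl2, 0 °C to rt
Reagents that add atoms: iodine, II
Why: Appel-type iodination converts the primary alcohol into the iodide by SN2 displacement of the oxyphosphonium group under neutral conditions that spare the ester and the remote stereocentre (the descriptor becomes S only because iodine raises the CIP rank of that arm).

Step 3
Reactants: 4 2-bromo-1,3-dimethylbenzene
Product: 5 2-bromo-4-iodo-1,3-dimethylbenzene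
Conditions: NIS (1.0 equiv), TFA, MeCN, rt, dark
Reagents that add atoms: N-iodosuccinimide, O=C1CCC(=O)N1I
Why: Electrophilic aromatic iodination should go to the ring position ortho to one methyl, para to the other and meta to bromine (the later C5), whereas the only other free type of position is meta to both methyls; one equivalent of NIS keeps it at mono-substitution.

Step 4
Reactants: 5 2-bromo-4-iodo-1,3-dimethylbenzene; 6 5-chloropentan-2-one
Product: 8 rac-2-(3-bromo-2,4-dimethylphenyl)-5-chloropentan-2-ol, via arylmagnesium chloride 7 (not isolated)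
Conditions: i-PrMgCl·LiCl, THF, 0 °C to rt; then 6, LaCl3·2LiCl, 0 °C; NH4Cl (aq), 0 °C
Reagents that add atoms: none
Why: Iodine–magnesium exchange with the turbo-Grignard reagent is far faster at the aryl iodide than at the doubly ortho-blocked aryl bromide, and LaCl3·2LiCl favours Grignard 1,2-addition to the enolisable ketone over deprotonation; the cold quench keeps the chloro alkoxide from closing to a tetrahydrofuran, and the racemic carbinol carbon becomes the achiral C4.

Step 5
Reactants: 8 rac-2-(3-bromo-2,4-dimethylphenyl)-5-chloropentan-2-ol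
Product: 9 2-bromo-4-(5-chloro-2-methylpentan-2-yl)-1,3-dimethylbenzene
Conditions: ZnMe2, TiCl4, CH2Cl2, −40 to 0 °C
Reagents that add atoms: dimethylzinc, C[Zn]C (methyl donor, passed on through dimethyltitanium dichloride, C[Ti](C)(Cl)Cl, formed in the flask with TiCl4)
Why: Titanium-mediated SN1 methylation of a tertiary benzylic alcohol: the dichlorotitanium alkoxide ionises to the benzylic cation, which takes a methyl group from titanium to give the quaternary C4, while the aryl bromide and the primary chloride are inert to the reagent.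

Step 6
Reactants: 3 methyl (S)-5-iodo-3-methylpentanoate; 9 2-bromo-4-(5-chloro-2-methylpentan-2-yl)-1,3-dimethylbenzene
Product: 11 methyl (R)-5-[3-(5-chloro-2-methylpentan-2-yl)-2,6-dimethylphenyl]-3-methylpentanoate, via alkylzinc iodide 10 (not isolated)
Conditions: 3, Zn dust, LiCl, THF, 40 °C; then 9, Pd(OAc)2 (cat.), SPhos, THF, 60 °C
Reagents that add atoms: none
Why: LiCl-promoted zinc insertion into the primary iodide gives an ester-tolerant alkylzinc reagent, and Negishi sp3–sp2 coupling with a bulky biarylphosphine–palladium catalyst should join it to the di-ortho-substituted aryl bromide (C9–C11) without touching the alkyl chloride or C13.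

Step 7
Reactants: 11 methyl (R)-5-[3-(5-chloro-2-methylpentan-2-yl)-2,6-dimethylphenyl]-3-methylpentanoate
Product: 12 methyl (R)-5-[3-bromo-5-(5-chloro-2-methylpentan-2-yl)-2,6-dimethylphenyl]-3-methylpentanoate
Conditions: Br2, AcOH, rt, dark
Reagents that add atoms: bromine, BrBr
Why: Electrophilic aromatic bromination should take the only free position that is ortho and para to the two methyl groups (C7), since the other free position C6 is meta to both and shielded by the tert-alkyl group; dark polar conditions avoid benzylic bromination.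

Step 8
Reactants: 12 methyl (R)-5-[3-bromo-5-(5-chloro-2-methylpentan-2-yl)-2,6-dimethylphenyl]-3-methylpentanoate
Product: 14 methyl (R)-5-[3-(5-chloro-2-methylpentan-2-yl)-5-hydroxy-2,6-dimethylphenyl]-3-methylpentanoate, via pinacol boronate 13 (not isolated)
Conditions: B2pin2, PdCl2(dppf) (cat.), KOAc, 1,4-dioxane, 90 °C; then Oxone (2KHSO5·KHSO4·K2SO4), acetone/H2O, 0 °C
Reagents that add atoms: bis(pinacolato)diboron, CC1(C)OB(OC1(C)C)B1OC(C)(C)C(C)(C)O1 (boryl group of 13); potassium peroxymonosulfate, OOS(=O)(=O)[O-].[K+] (phenol oxygen of 14)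
Why: Miyaura borylation of the aryl bromide followed by oxidative ipso-hydroxylation of the aryl boronate (aryl shift from boron to oxygen) gives the phenol under conditions that are never basic enough to let a phenoxide cyclise early and that spare the ester and the alkyl chloride.

Step 9
Reactants: 14 methyl (R)-5-[3-(5-chloro-2-methylpentan-2-yl)-5-hydroxy-2,6-dimethylphenyl]-3-methylpentanoate
Product: 15 methyl (3R)-5-[3-(5-bromo-2-methylpentan-2-yl)-5-hydroxy-2,6-dimethylphenyl]-3-methylpentanoate
Conditions: LiBr (excess), 2-butanone, reflux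
Reagents that add atoms: lithium bromide, [Li+].[Br-]
Why: Finkelstein halide exchange (SN2) at the primary chloride is driven by the excess of LiBr and the low solubility of LiCl in the ketone solvent, and the neutral phenol does not alkylate under these conditions.

Step 10
Reactants: 15 methyl (3R)-5-[3-(5-bromo-2-methylpentan-2-yl)-5-hydroxy-2,6-dimethylphenyl]-3-methylpentanoate
Product: 16 methyl (10R,13R)-7-oxolabda-5,8-dien-15-oate
Conditions: N-(9-anthracenylmethyl)cinchonidinium or N-(9-anthracenylmethyl)cinchoninium bromide (20 mol%; pseudo-enantiomer chosen for the 10R configuration of 16), Cs2CO3 (powdered), toluene (0.01 M), 0 °C to rt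
Reagents that add atoms: none
Why: Proposed new method: carbonate deprotonates the phenol, and the ammonium phenoxide, an ambident nucleophile, displaces the primary bromide at C1 through its para carbon C10 in an intramolecular SN2 reaction, which forms C1–C10 and leaves the cross-conjugated 5,8-dien-7-one because the C20 methyl on C10 blocks re-aromatisation. The closest known reaction types are the base-mediated para-C-alkylative cyclisation of meta-tethered 4-methylphenols to fused 4-methylcyclohexa-2,5-dienones and the asymmetric alkylative dearomatisation of phenols and naphthols under chiral phase-transfer or transition-metal catalysis. Ring A closes in the 6-exo-tet mode. The new quaternary stereocentre C10 (R in the dienone, the later 10β-methyl) is to be set by the chiral cation: in toluene only the tight ammonium–phenoxide ion pair should be in solution, the anthracenylmethyl wall covers one face of the phenoxide and the tether closes on the open face, while the remote C13 centre gives no bias and makes the two outcomes diastereomers. The step needs C10- over C6- and O-alkylation and one face of C10: the C4 gem-dimethyl group clashes with the C20 methyl unless C3 stands out of the ring plane beside C10, which holds C1 over C10 and away from C6, intramolecular O-alkylation would need a strained meta-bridged eight-membered ether and high dilution suppresses intermolecular ether formation, whereas the facial choice rests on the counter-cation alone.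

Step 11
Reactants: 16 methyl (10R,13R)-7-oxolabda-5,8-dien-15-oate
Product: 17 (10R,13R)-7-oxolabda-5,8-dien-15-oic acid
Conditions: LiOH·H2O, THF/MeOH/H2O, rt; then HCl (aq) to pH 3, 0 °C
Reagents that add atoms: lithium hydroxide, [Li+].[OH-]
Why: Ester saponification frees the C15 acid, whose carboxylate is the form of the side chain that survives the dissolving-metal steps; C13 is β to the carboxyl and C10 is quaternary, so nothing can epimerise.

Step 12
Reactants: 17 (10R,13R)-7-oxolabda-5,8-dien-15-oic acid
Product: 19 (5S,10S,13R)-7-oxolabd-8-en-15-oic acid, via dilithium dienolate 18 (not isolated)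
Conditions: Li, NH3(l)/THF, −78 °C; isoprene; then NH4Cl
Reagents that add atoms: none
Why: Birch-type dissolving-metal conjugate reduction of the cross-conjugated dienone should take place on the less substituted enone arm (C5=C6, no α-substituent) and stop at the cross-conjugated dienolate; C5 is protonated from the α-face, anti to the angular C20 methyl, which sets the trans ring fusion (5α-H), and the quench protonates C6 to give the 8-en-7-one.

Step 13
Reactants: 19 (5S,10S,13R)-7-oxolabd-8-en-15-oic acid
Product: 21 (5S,9R,10S,13R)-7-(trifluoromethanesulfonyloxy)labd-7-en-15-oic acid, via dilithium enolate 20 (not isolated)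
Conditions: Li, t-BuOH (1 equiv), NH3(l)/THF, −78 °C; isoprene; NH3 removed; PhNTf2, THF, −78 to 0 °C; then HCl (aq, dilute)
Reagents that add atoms: N-phenylbis(trifluoromethanesulfonimide), O=S(=O)(N(c1ccccc1)S(=O)(=O)C(F)(F)F)C(F)(F)F
Why: Second dissolving-metal conjugate reduction with regiospecific enolate trapping: C9 is protonated from the α-face, anti to the C20 methyl, which places the side chain equatorial (9α-H), and the C7 enolate oxygen, far more nucleophilic than the lithium carboxylate, is O-sulfonylated to fix the double bond at C7=C8.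

Step 14
Reactants: 21 (5S,9R,10S,13R)-7-(trifluoromethanesulfonyloxy)labd-7-en-15-oic acid
Product: 22 (5S,9S,10S,13R)-labd-7-en-15-oic acid
Conditions: Pd(OAc)2 (cat.), PPh3, HCO2H, Et3N, DMF, 60 °C
Reagents that add atoms: none
Why: Palladium-catalysed formate reduction of an enol triflate (oxidative addition of zerovalent palladium into the C7–O bond, formate-to-hydride exchange with loss of CO2, reductive elimination) should give the 7-ene without moving the double bond or touching C9.

Step 15
Reactants: 22 (5S,9S,10S,13R)-labd-7-en-15-oic acid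
Product: 23 (5S,7R,8S,9R,10S,13R)-7,8-epoxylabdan-15-oic acid (7α,8α-epoxide)
Conditions: mCPBA, Na2HPO4, CH2Cl2, 0 °C
Reagents that add atoms: 3-chloroperoxybenzoic acid, OOC(=O)c1cccc(Cl)c1
Why: Prilezhaev epoxidation of the only alkene; the peracid should approach the α-face because the β-face of C8 is screened by the axial C20 methyl, which sets the 7α,8α-epoxide and with it the C7 oxygen of the target.

Step 16
Reactants: 23 (5S,7R,8S,9R,10S,13R)-7,8-epoxylabdan-15-oic acid
Product: 24 (5S,7R,9R,10S,13R)-7-hydroxylabd-8(17)-en-15-oic acid (7α-OH)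
Conditions: LiNEt2 (excess), Et2O/THF, 0 °C to reflux; then HCl (aq, dilute), 0 °C
Reagents that add atoms: none
Why: Base-promoted epoxide-to-allylic-alcohol isomerisation (syn β-elimination within a lithium amide–epoxide complex): the amide should remove a proton from the C17 methyl group in preference to the tertiary H9 or the C6 methylene, the C8–O bond breaks and the C7–O bond keeps its α-configuration, which gives the exocyclic 8(17)-ene and the axial 7α-alcohol.

Step 17
Reactants: 24 (5S,7R,9R,10S,13R)-7-hydroxylabd-8(17)-en-15-oic acid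
Product: 26 (5S,7R,9R,10S,13R)-7-acetoxylabd-8(17)-en-15-oic acid, via mixed acetic anhydride 25 (not isolated)
Conditions: Ac2O, pyridine, DMAP (cat.), rt; then H2O
Reagents that add atoms: acetic anhydride, CC(=O)OC(C)=O
Why: DMAP-catalysed acetylation of the axial secondary allylic alcohol proceeds with retention at C7; the carboxyl group is acetylated too, to a mixed anhydride that pyridine and water cleave at the acetyl carbonyl during work-up to return the free acid.

**Compound list**

1 | methyl hydrogen (R)-3-methylglutarate | OC(=O)C[C@@H](C)CC(=O)OC | starting material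
2 | methyl (R)-5-hydroxy-3-methylpentanoate | OCC[C@@H](C)CC(=O)OC | intermediate
3 | methyl (S)-5-iodo-3-methylpentanoate | ICC[C@@H](C)CC(=O)OC | intermediate
4 | 2-bromo-1,3-dimethylbenzene | Cc1cccc(C)c1Br | starting material
5 | 2-bromo-4-iodo-1,3-dimethylbenzene | Cc1ccc(I)c(C)c1Br | intermediate
6 | 5-chloropentan-2-one | CC(=O)CCCCl | starting material
7 | (3-bromo-2,4-dimethylphenyl)magnesium chloride (LiCl complex) | Cc1ccc([Mg]Cl)c(C)c1Br | intermediate (not isolated)
8 | rac-2-(3-bromo-2,4-dimethylphenyl)-5-chloropentan-2-ol | CC(O)(CCCCl)c1ccc(C)c(Br)c1C | intermediate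
9 | 2-bromo-4-(5-chloro-2-methylpentan-2-yl)-1,3-dimethylbenzene | CC(C)(CCCCl)c1ccc(C)c(Br)c1C | intermediate
10 | (S)-(5-methoxy-3-methyl-5-oxopentyl)zinc iodide | I[Zn]CC[C@@H](C)CC(=O)OC | intermediate (not isolated)
11 | methyl (R)-5-[3-(5-chloro-2-methylpentan-2-yl)-2,6-dimethylphenyl]-3-methylpentanoate | CC(C)(CCCCl)c1ccc(C)c(CC[C@@H](C)CC(=O)OC)c1C | intermediate
12 | methyl (R)-5-[3-bromo-5-(5-chloro-2-methylpentan-2-yl)-2,6-dimethylphenyl]-3-methylpentanoate | CC(C)(CCCCl)c1cc(Br)c(C)c(CC[C@@H](C)CC(=O)OC)c1C | intermediate
13 | methyl (R)-5-[3-(5-chloro-2-methylpentan-2-yl)-2,6-dimethyl-5-(4,4,5,5-tetramethyl-1,3,2-dioxaborolan-2-yl)phenyl]-3-methylpentanoate | CC(C)(CCCCl)c1cc(B2OC(C)(C)C(C)(C)O2)c(C)c(CC[C@@H](C)CC(=O)OC)c1C | intermediate (not isolated)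
14 | methyl (R)-5-[3-(5-chloro-2-methylpentan-2-yl)-5-hydroxy-2,6-dimethylphenyl]-3-methylpentanoate | CC(C)(CCCCl)c1cc(O)c(C)c(CC[C@@H](C)CC(=O)OC)c1C | intermediate
15 | methyl (3R)-5-[3-(5-bromo-2-methylpentan-2-yl)-5-hydroxy-2,6-dimethylphenyl]-3-methylpentanoate | Oc1cc(C(C)(C)CCCBr)c(C)c(CC[C@@H](C)CC(=O)OC)c1C | intermediate (precursor of the key step)
16 | methyl (10R,13R)-7-oxolabda-5,8-dien-15-oate | CC1=C(CC[C@@H](C)CC(=O)OC)[C@@]2(C)CCCC(C)(C)C2=CC1=O | intermediate (product of the key step)
17 | (10R,13R)-7-oxolabda-5,8-dien-15-oic acid | CC1=C(CC[C@@H](C)CC(=O)O)[C@@]2(C)CCCC(C)(C)C2=CC1=O | intermediate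
18 | dilithium (5S,10S,13R)-7-oxidolabda-6,8-dien-15-oate | CC1=C(CC[C@@H](C)CC(=O)[O-])[C@@]2(C)CCCC(C)(C)[C@@H]2C=C1[O-].[Li+].[Li+] | intermediate (not isolated)
19 | (5S,10S,13R)-7-oxolabd-8-en-15-oic acid (5α-H) | CC1=C(CC[C@@H](C)CC(=O)O)[C@@]2(C)CCCC(C)(C)[C@@H]2CC1=O | intermediate
20 | dilithium (5S,9R,10S,13R)-7-oxidolabd-7-en-15-oate | CC1=C([O-])C[C@H]2C(C)(C)CCC[C@]2(C)[C@H]1CC[C@@H](C)CC(=O)[O-].[Li+].[Li+] | intermediate (not isolated)
21 | (5S,9R,10S,13R)-7-(trifluoromethanesulfonyloxy)labd-7-en-15-oic acid | CC1=C(OS(=O)(=O)C(F)(F)F)C[C@H]2C(C)(C)CCC[C@]2(C)[C@H]1CC[C@@H](C)CC(=O)O | intermediate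
22 | (5S,9S,10S,13R)-labd-7-en-15-oic acid | CC1=CC[C@H]2C(C)(C)CCC[C@]2(C)[C@H]1CC[C@@H](C)CC(=O)O | intermediate
23 | (5S,7R,8S,9R,10S,13R)-7,8-epoxylabdan-15-oic acid (7α,8α-epoxide) | C[C@]12O[C@@H]2C[C@H]3C(C)(C)CCC[C@]3(C)[C@H]1CC[C@@H](C)CC(=O)O | intermediate
24 | (5S,7R,9R,10S,13R)-7-hydroxylabd-8(17)-en-15-oic acid (7α-OH) | C=C1[C@H](O)C[C@H]2C(C)(C)CCC[C@]2(C)[C@H]1CC[C@@H](C)CC(=O)O | intermediate
25 | acetic (5S,7R,9R,10S,13R)-7-acetoxylabd-8(17)-en-15-oic anhydride | C=C1[C@H](OC(C)=O)C[C@H]2C(C)(C)CCC[C@]2(C)[C@H]1CC[C@@H](C)CC(=O)OC(C)=O | intermediate (not isolated)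
26 | (5S,7R,9R,10S,13R)-7-acetoxylabd-8(17)-en-15-oic acid (CNP0156001.3; 7α-OAc, 5α-H, 9α-H, 10β-CH3) | C=C1[C@H](OC(C)=O)C[C@H]2C(C)(C)CCC[C@]2(C)[C@H]1CC[C@@H](C)CC(=O)O | target

**Step count**

Total steps: 17.
Longest linear sequence: 15 steps (steps 3–17, from 2-bromo-1,3-dimethylbenzene 4). The side-chain fragment 3 is made in two steps and joins at step 6.

**Steps most likely to fail**

1. Step 10 (key step, proposed new method). The cation sits at the oxygen, far from C10, so facial discrimination may be poor, and unpaired phenoxide may cyclise in the background without any control. Fallback with known chemistry: setting out from 15, the phenoxide is cyclised with KOt-Bu in t-BuOH without any chiral additive. This plain base-mediated para-C-alkylation should give 16 together with its C10 epimer, methyl (10S,13R)-7-oxolabda-5,8-dien-15-oate F1. The two diastereomers are separated by preparative HPLC on a polysaccharide chiral stationary phase, and the route is rejoined at 16. C10 is then secured by separation and not by induction.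

2. Step 13. The dianion may dissolve poorly once ammonia is removed, and carboxylate, tert-butoxide or amide may consume the triflimide, so that O-sulfonylation stays incomplete and the enolate is merely protonated. Fallback: setting out from 19, LiAlH4 reduces both the carboxyl group and the enone carbonyl to (5S,10S,13R)-labd-8-ene-7,15-diol F2 (C7 epimers). MnO2 re-oxidises only the allylic alcohol to (5S,10S,13R)-15-hydroxylabd-8-en-7-one F3, and TBSCl/imidazole gives (5S,10S,13R)-15-(tert-butyldimethylsilyloxy)labd-8-en-7-one F4. Li/NH3/t-BuOH reduction then leads through lithium (5S,9R,10S,13R)-15-(tert-butyldimethylsilyloxy)labd-7-en-7-olate F5, which is trapped with PhNTf2 as (5S,9R,10S,13R)-15-(tert-butyldimethylsilyloxy)labd-7-en-7-yl trifluoromethanesulfonate F6. Pd(OAc)2/PPh3/HCO2H/Et3N reduces this to tert-butyldimethylsilyl (5S,9S,10S,13R)-labd-7-en-15-yl ether F7, and Jones reagent (CrO3, H2SO4, acetone, 0 °C) cleaves the silyl ether and oxidises C15 to the acid, which rejoins the route at 22.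

3. Step 5. The ortho-methyl group twists the tertiary benzylic cation out of conjugation, so proton loss to the alkene or capture by the chloride may outrun methyl transfer from titanium. Fallback: setting out from 5, the same iodine–magnesium exchange is followed by addition to acetone, which gives 2-(3-bromo-2,4-dimethylphenyl)propan-2-ol F8. Allyltrimethylsilane with FeCl3 (cat.) in CH2Cl2 captures the cation with a far better carbon nucleophile to give 2-bromo-1,3-dimethyl-4-(2-methylpent-4-en-2-yl)benzene F9. Hydroboration with 9-BBN and NaBO3 oxidation gives 4-(3-bromo-2,4-dimethylphenyl)-4-methylpentan-1-ol F10, and Appel chlorination (PPh3, CCl4) brings the route back to 9.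

**Further compounds**

F1 | step 10 | methyl (10S,13R)-7-oxolabda-5,8-dien-15-oate | CC1=C(CC[C@@H](C)CC(=O)OC)[C@]2(C)CCCC(C)(C)C2=CC1=O
F2 | step 13 | (5S,10S,13R)-labd-8-ene-7,15-diol (C7 epimers) | CC1=C(CC[C@@H](C)CCO)[C@@]2(C)CCCC(C)(C)[C@@H]2CC1O
F3 | step 13 | (5S,10S,13R)-15-hydroxylabd-8-en-7-one | CC1=C(CC[C@@H](C)CCO)[C@@]2(C)CCCC(C)(C)[C@@H]2CC1=O
F4 | step 13 | (5S,10S,13R)-15-(tert-butyldimethylsilyloxy)labd-8-en-7-one | CC1=C(CC[C@@H](C)CCO[Si](C)(C)C(C)(C)C)[C@@]2(C)CCCC(C)(C)[C@@H]2CC1=O
F5 | step 13 | lithium (5S,9R,10S,13R)-15-(tert-butyldimethylsilyloxy)labd-7-en-7-olate (not isolated) | CC1=C([O-])C[C@H]2C(C)(C)CCC[C@]2(C)[C@H]1CC[C@@H](C)CCO[Si](C)(C)C(C)(C)C.[Li+]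
F6 | step 13 | (5S,9R,10S,13R)-15-(tert-butyldimethylsilyloxy)labd-7-en-7-yl trifluoromethanesulfonate | CC1=C(OS(=O)(=O)C(F)(F)F)C[C@H]2C(C)(C)CCC[C@]2(C)[C@H]1CC[C@@H](C)CCO[Si](C)(C)C(C)(C)C
F7 | step 13 | tert-butyldimethylsilyl (5S,9S,10S,13R)-labd-7-en-15-yl ether | CC1=CC[C@H]2C(C)(C)CCC[C@]2(C)[C@H]1CC[C@@H](C)CCO[Si](C)(C)C(C)(C)C
F8 | step 5 | 2-(3-bromo-2,4-dimethylphenyl)propan-2-ol | CC(C)(O)c1ccc(C)c(Br)c1C
F9 | step 5 | 2-bromo-1,3-dimethyl-4-(2-methylpent-4-en-2-yl)benzene | C=CCC(C)(C)c1ccc(C)c(Br)c1C
F10 | step 5 | 4-(3-bromo-2,4-dimethylphenyl)-4-methylpentan-1-ol | OCCCC(C)(C)c1ccc(C)c(Br)c1C
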